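**Late readings.** At the last reading of the south-east run, 72.0 h, I added left-handed product to left-handed substrate and took away the left-handed part of the charge, 50.0 %. The difference, 16 percentage points, I called the crossing: the net material that the racemization catalyst has carried from the right-handed side to the left in this dynamic kinetic resolution, read with the scatter of two readings. Mirror symmetry makes zero its natural origin, the mark of a racemate whose hands never interconvert.

| flask | left-handed substrate | right-handed substrate | partner | racemization catalyst | temperature | remark | time |
|---|---|---|---|---|---|---|---|
| south | 0.020 M | 0.020 M | 0.030 M | 40 µM | 82 °C | run made earlier |  |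
| east | 0.020 M | 0.020 M | 0.12 M | 40 µM | 99 °C | run made earlier |  |
| south-east | 0.020 M | 0.020 M | 0.060 M | 60 µM | 82 °C | run made earlier |  |
| summer | 0.020 M | 0.020 M | 0.0600 M | 40 µM | 105 °C |  | 25 h |
| spring | 0.020 M | 0.020 M | 0.0600 M | 40 µM | 90 °C |  | 25 h |
| dawn | 0.020 M | 0.020 M | 0.0600 M | 40 µM | 75 °C |  | 25 h |

- south (time / h: left-handed product / %, left-handed substrate / %): 6.00: 16.6, 34.5; 20.0: 30.5, 26.3; 40.0: 37.9, 21.9; 60.0: 40.2, 20.0; 72.0: 40.0, 20.2
- east (time / h: left-handed product / %, left-handed substrate / %): 2.00: 37.1, 13.9; 4.00: 46.8, 6.2; 8.00: 52.2, 2.5; 12.0: 52.8, 0.8; 25.0: 54.6, 0
- south-east (time / h: left-handed product / %, left-handed substrate / %): 6.00: 27.8, 25.7; 20.0: 48.7, 13.2; 40.0: 57.4, 7.3; 60.0: 61.1, 4.5; 72.0: 62.8, 3.5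

(each reading ± 0.5 percentage points)

- partner is single-handed; left-handed substrate and right-handed substrate are mirror images of each other, charged as a racemate, each of them at the stated concentration
- the numbers in the tables scatter by 0.5 percentage points (one standard deviation)
- the handed part of partner does not stay in what it makes, so the products of the two hands are mirror images too

- which flask leads in amount of left-handed product, in percent of the left-handed substrate and right-handed substrate together charged ("all alike" within 1.5 percentage points) (summer / spring / dawn / all alike)
- how much left-handed product is there at the end, in percent of the left-handed substrate and right-handed substrate together charged: summer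
- how much left-handed product is there at the end, in percent of the left-handed substrate and right-handed substrate together charged: spring
- how much left-handed product is there at the end, in percent of the left-handed substrate and right-handed substrate together charged: dawn

**First instants.** At the start the two hands were equal, so the catalyst had no net traffic to carry, and at 6.00 h the south-east crossing read 3.5 points.

**The middle.** By 20.0 h left-handed substrate in south-east had fallen to 13.2 % and the crossing had grown to 12 points, as coupling drained the left side and the catalyst refilled it.

**The end.** In the south run left-handed product read 40.2 % at 60.0 h and 40.0 % at 72.0 h, two readings that lie within their scatter of 0.5 points and so show a slowing but not a stop, with the crossing reading 10 points, while the east run ended at 4.6 points.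

**My reckoning.** Left-handed product is the left-handed part of the charge plus the crossing minus the unused left-handed substrate. For summer I held east's crossing and allowed the 2.5 % that east still held at 8.00 h, summer having less partner, which gave 52.1 %.

**The forecast.** It named spring as leader, with 53.5 % in summer, 55 % in spring and 45 % in dawn, reasoning that “hot, partner-rich conditions outrun racemization”. For summer it stood above my figure.

**The result.** The flasks gave 48.1 % in summer, 52.5 % in spring and 45.9 % in dawn, with spring leading.

    partner → decomposed reagent (k = 0.0240 h⁻¹, Ea = 109 kJ mol⁻¹)
    partner + left-handed substrate → left-handed product (k = 4.70 M⁻¹ h⁻¹, Ea = 61.0 kJ mol⁻¹)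
    left-handed substrate + racemization catalyst ⇌ right-handed substrate + racemization catalyst, rate k3*[racemization catalyst]*[left-handed substrate] forward; the back reaction follows from the equilibrium constant (k = 3100 M⁻¹ h⁻¹, Ea = 55.0 kJ mol⁻¹)
    partner ⇌ dormant form (K = 0.160, k = 0.140 h⁻¹, Ea = 120 kJ mol⁻¹, ΔH = −11.0 kJ mol⁻¹)
    partner + right-handed substrate → right-handed product (k = 2.50 M⁻¹ h⁻¹, Ea = 91.0 kJ mol⁻¹)
    (constants at 90 °C)

**Summer's ledger.** Summer's crossing came to 3.8 points, less than the 16 points of south-east, and 5.65 % of left-handed substrate stood unused at 25.0 h, with partner, the limiting reagent, down to 1.60 %. The step from partner + right-handed substrate to right-handed product is part of the reason: summer without that step gave 72.1 % of left-handed product against 48.1 %. What temperature does to the step from partner + left-handed substrate to left-handed product is one effect on the gap between summer and dawn: without it that gap went from 2.2 points to −29 points. The repeat of summer at 130 °C ended with left-handed product at 33.4 % and left-handed substrate at 11.9 %, so its crossing was −4.7 points.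

Readings and results were computed for substances that don't exist.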